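The dihydrobenzofuran ring (O1, C2, C3, C3a, C7a) is read as the 8–5′ dehydrodimer of two identical 4-hydroxycinnamoyl units. C3 is the α-carbon of one unit, C3a the carbon ortho to the phenol oxygen O1 of the other, and C2 the β-carbon that becomes a para-quinone methide terminus. One Ag2O oxidation of a monomeric N-(4-hydroxycinnamoyl)camphorsultam joins C3 to C3a by radical coupling and closes O1–C2 by oxa-1,6-addition, setting both stereocentres under auxiliary control. The precursor therefore stands at the acid oxidation level and carries neither resorcinol ring. Both auxiliaries are later exchanged, in two directions at once, for the two 2,4-dihydroxyphenyl ketones.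

Key step: step 3

Assumption: the (2R)-bornane-10,2-sultam is taken to direct bond formation to the Cα-re face of the enoyl unit (s-cis, C=O/SO2-anti conformer), which corresponds to (3R). The sense can be checked on the dimer by X-ray analysis against the known auxiliary centres. If it proves opposite, the equally commercial antipodal sultam is used with no other change.

Step 1
Reactants: 1 (E)-4-acetoxycinnamic acid; 2 (1S)-(−)-2,10-camphorsultam [(2R)-bornane-10,2-sultam]
Product: 4 N-[(E)-4-acetoxycinnamoyl]-(2R)-bornane-10,2-sultam, via (E)-4-acetoxycinnamoyl chloride 3 (not isolated)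
Conditions: (COCl)2, cat. DMF, CH2Cl2, 0 °C to rt, concentrate; then 2, Et3N, cat. DMAP, CH2Cl2, 0 °C to rt
Reagents that add atoms: none
Why: Acid chloride formation and DMAP-catalysed N-acylation of the acidic sultam N–H is the standard entry to N-enoyl camphorsultams, the acetate keeps the phenol from acylating, and no stereocentre is formed.

Step 2
Reactants: 4 N-[(E)-4-acetoxycinnamoyl]-(2R)-bornane-10,2-sultam
Product: 5 N-[(E)-4-hydroxycinnamoyl]-(2R)-bornane-10,2-sultam
Conditions: pyrrolidine (2 equiv), CH2Cl2, 0 °C to rt
Reagents that add atoms: none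
Why: Chemoselective aminolysis of an aryl acetate: the phenyl ester is far more electrophilic toward a secondary amine than the conjugated, hindered N-enoyl sultam, so only the phenol is set free and the (E)-alkene and the auxiliary stay untouched.

Step 3
Reactants: 5 N-[(E)-4-hydroxycinnamoyl]-(2R)-bornane-10,2-sultam (two molecules)
Product: 8 trans-(2R,3R)-dihydrobenzofuran bis(N-acylsultam) dimer, via phenoxyl radical 6 (not isolated), via para-quinone methide phenol 7 (not isolated)
Conditions: Ag2O (0.55 equiv per 5), dry CH2Cl2, rt, dark, N2; chromatography, then recrystallisation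
Reagents that add atoms: none
Why: Ag2O removes one electron and one proton from each phenol 5 to give the delocalised phenoxyl radical 6, two such radicals combine between Cα of one and the carbon ortho to oxygen of the other, and tautomerisation restores the second arene and leaves para-quinone methide 7. The regenerated ortho-phenol then adds to the quinone methide terminus in a 5-exo-trig oxa-1,6-conjugate addition that closes the dihydrofuran ring and rearomatises the first ring, so that C3–C3a and O1–C2 arise in one operation. The closest known reaction type is the biomimetic 8–5′ oxidative dimerisation of 4-hydroxycinnamic acid derivatives with Ag2O, including its auxiliary-controlled form with camphorsultam amides of ferulic acid. C3 is controlled by the sultam on the unit that reacts at Cα: in the s-cis, C=O/SO2-anti conformer the auxiliary shields the Cα-si face, so the partner bonds to the Cα-re face, which corresponds to (3R). C2 is controlled by C3, because the closure is reversible through 7 and the trans arrangement of the aryl and acyl groups is both the faster formed and the more stable one, which gives (2R). The step needs 8–5′ regioselectivity over 8–8′, 8–O–4′ and 5–5′ coupling and no over-oxidation: the bulky acyl sultam disfavours the union of two Cα centres, the phenol of the product is no longer conjugated and is harder to oxidise, the oxidant is limited to one electron per monomer, and the minor (2S,3S) product is a diastereomer that chromatography and crystallisation should remove.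

Step 4
Reactants: 8 trans-(2R,3R)-dihydrobenzofuran bis(N-acylsultam) dimer
Product: 9 MOM ether of 8
Conditions: MOMCl, i-Pr2NEt, CH2Cl2, 0 °C to rt
Reagents that add atoms: chloromethyl methyl ether (MOMCl), COCCl
Why: MOM protection (O-alkylation of the phenol under a weak amine base) blocks the one phenol whose phenoxide could reopen the ring through the quinone methide in the later basic step, and i-Pr2NEt is too weak to deprotonate C3, so both stereocentres persist.

Step 5
Reactants: 9 MOM ether of 8
Product: 10 (2R,3R)-bis(Weinreb amide)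
Conditions: MeNH(OMe)·HCl, AlMe3, CH2Cl2, 0 °C to rt; aq. potassium sodium tartrate work-up
Reagents that add atoms: N,O-dimethylhydroxylamine hydrochloride, CNOC.Cl
Why: Aluminium amide aminolysis of N-acyl sultams (Weinreb amide synthesis) displaces both auxiliaries under Lewis acidic, essentially non-basic conditions, so that C3–H is not removed, the MOM ether and the (E)-alkene survive, and the sultam is recovered.

Step 6
Reactants: 11 4-bromoresorcinol
Product: 12 1-bromo-2,4-bis(methoxymethoxy)benzene
Conditions: MOMCl (2.5 equiv), i-Pr2NEt, CH2Cl2, 0 °C to rt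
Reagents that add atoms: chloromethyl methyl ether (MOMCl), COCCl
Why: Double MOM protection of the resorcinol masks both acidic O–H groups before metalation and gives acetals that tolerate, and through the ortho oxygen stabilise, the arylmagnesium reagent.

Step 7
Reactants: 10 (2R,3R)-bis(Weinreb amide); 12 1-bromo-2,4-bis(methoxymethoxy)benzene (5 equiv)
Product: 14 penta-MOM ether of the target, via arylmagnesium bromide 13 (not isolated)
Conditions: 12, Mg turnings, LiCl, THF, rt; then 10, THF, −30 to 0 °C; AcOH quench at −30 °C
Reagents that add atoms: none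
Why: Weinreb ketone synthesis run in two directions: the aryl Grignard reagent adds 1,2 to both amides to give magnesium chelates that collapse to the ketones only on the acidic quench, which excludes over-addition and 1,4-addition to the nascent chalcone, while the low temperature and the non-basic quench hold back deprotonation at C3, so that C2 and C3 are carried through unchanged.

Step 8
Reactants: 14 penta-MOM ether of the target
Product: 15 target (2R,3R)
Conditions: HCl (0.5 M), MeOH–THF, 40 °C
Reagents that add atoms: none
Why: Acid-catalysed acetal cleavage (transacetalisation of the five MOM ethers to methanol) frees all phenols without base, which the β-aryloxy ketone would answer by E1cB ring opening, and the mild temperature limits flavanone closure of the 2′-hydroxychalcone and enolisation at C3, whose only stable outcome is in any case the trans isomer fixed by C2.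

Compound list
1 | (E)-4-acetoxycinnamic acid | CC(=O)Oc1ccc(/C=C/C(=O)O)cc1 | starting material
2 | (1S)-(−)-2,10-camphorsultam, i.e. (2R)-bornane-10,2-sultam | O=S1(=O)C[C@@]23CC[C@@H](C2(C)C)C[C@H]3N1 | starting material
3 | (E)-4-acetoxycinnamoyl chloride | CC(=O)Oc1ccc(/C=C/C(=O)Cl)cc1 | intermediate
4 | N-[(E)-4-acetoxycinnamoyl]-(2R)-bornane-10,2-sultam | CC(=O)Oc1ccc(/C=C/C(=O)N2[C@@H]3C[C@H]4CC[C@]3(CS2(=O)=O)C4(C)C)cc1 | intermediate
5 | N-[(E)-4-hydroxycinnamoyl]-(2R)-bornane-10,2-sultam | Oc1ccc(/C=C/C(=O)N2[C@@H]3C[C@H]4CC[C@]3(CS2(=O)=O)C4(C)C)cc1 | intermediate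
6 | phenoxyl radical of 5 | [O]c1ccc(/C=C/C(=O)N2[C@@H]3C[C@H]4CC[C@]3(CS2(=O)=O)C4(C)C)cc1 | intermediate
7 | 8–5′-coupled open form: para-quinone methide whose exocyclic CH carries a stereocentre (S by CIP, same spatial arrangement as C3 of 8) bearing the acyl sultam and a 2-hydroxy-5-[(E)-2-(sultam-carbonyl)vinyl]phenyl group | O=C1C=CC(=C[C@H](C(=O)N2[C@@H]3C[C@H]4CC[C@]3(CS2(=O)=O)C4(C)C)c2cc(/C=C/C(=O)N3[C@@H]4C[C@H]5CC[C@]4(CS3(=O)=O)C5(C)C)ccc2O)C=C1 | intermediate
8 | trans-(2R,3R)-2-(4-hydroxyphenyl)-2,3-dihydrobenzofuran with C(O)-(2R)-bornane-10,2-sultam at C3 and (E)-CH=CH-C(O)-(2R)-bornane-10,2-sultam at C5 | O=C(/C=C/c1ccc2c(c1)[C@@H](C(=O)N1[C@@H]3C[C@H]4CC[C@]3(CS1(=O)=O)C4(C)C)[C@H](c1ccc(O)cc1)O2)N1[C@@H]2C[C@H]3CC[C@]2(CS1(=O)=O)C3(C)C | intermediate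
9 | MOM ether of 8 (4-methoxymethoxyphenyl at C2), (2R,3R) | O=C(/C=C/c1ccc2c(c1)[C@@H](C(=O)N1[C@@H]3C[C@H]4CC[C@]3(CS1(=O)=O)C4(C)C)[C@H](c1ccc(OCOC)cc1)O2)N1[C@@H]2C[C@H]3CC[C@]2(CS1(=O)=O)C3(C)C | intermediate
10 | (2R,3R)-bis(Weinreb amide): N-methoxy-N-methyl carboxamide at C3 and (E)-N-methoxy-N-methylacrylamide at C5, 4-methoxymethoxyphenyl at C2 | O=C(/C=C/c1ccc2c(c1)[C@@H](C(=O)N(C)OC)[C@H](c1ccc(OCOC)cc1)O2)N(C)OC | intermediate
11 | 4-bromoresorcinol (4-bromobenzene-1,3-diol) | Oc1ccc(Br)c(O)c1 | starting material
12 | 1-bromo-2,4-bis(methoxymethoxy)benzene | COCOc1ccc(Br)c(OCOC)c1 | intermediate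
13 | [2,4-bis(methoxymethoxy)phenyl]magnesium bromide | COCOc1ccc([Mg]Br)c(OCOC)c1 | intermediate
14 | penta-MOM ether of the target, (2R,3R) | O=C(/C=C/c1ccc2c(c1)[C@@H](C(=O)c1ccc(OCOC)cc1OCOC)[C@H](c1ccc(OCOC)cc1)O2)c1ccc(OCOC)cc1OCOC | intermediate
15 | (E)-3-[(2R,3R)-3-(2,4-dihydroxybenzoyl)-2-(4-hydroxyphenyl)-2,3-dihydrobenzofuran-5-yl]-1-(2,4-dihydroxyphenyl)prop-2-en-1-one | O=C(/C=C/c1ccc2c(c1)[C@@H](C(=O)c1ccc(O)cc1O)[C@H](c1ccc(O)cc1)O2)c1ccc(O)cc1O | target

Total step count: 8. Longest linear sequence: 7 (steps 1, 2, 3, 4, 5, 7, 8).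

Steps most likely to fail

1. Step 3. The radical coupling may show poor facial selectivity. Material may also be lost to 8–8′ coupling and to oligomerisation of the bulky monomer. The fallback sets out from 1 and comes back at 10; it gives up the auxiliary and secures the absolute configuration by resolution.
- Acid 1 is heated in MeOH with cat. H2SO4, which esterifies the acid and removes the acetate by transesterification, to give methyl (E)-4-hydroxycinnamate F1.
- Ag2O in benzene–acetone dimerises it to the racemic trans-dihydrobenzofuran diester F2.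
- MOMCl and i-Pr2NEt give the racemic MOM-protected diester F3.
- AlMe3 and MeNH(OMe)·HCl convert both esters into the racemic bis(Weinreb amide).
- Preparative HPLC on a chiral stationary phase separates this into 10 and the (2S,3S)-bis(Weinreb amide) F4.

2. Step 7. The Grignard reagent may deprotonate C3, which leads to β-elimination of the aryloxide and ring opening. The ortho-substituted reagent may also add only slowly to the hindered C3 amide. The fallback sets out from 10 and comes back at 14.
- i-Bu2AlH in THF at −78 °C reduces both amides to the (2R,3R)-dialdehyde F5.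
- Reagent 13 adds at −78 °C to the far more electrophilic aldehydes to give the bis(carbinol) F6, a mixture of epimers at the two carbinol carbons only.
- Dess–Martin periodinane buffered with NaHCO3 oxidises both carbinols to 14.

3. Step 5. Displacement at the hindered C3 acyl sultam may be incomplete, or the nucleophile may attack at sulfur and open the sultam ring. The fallback sets out from 9 and comes back at 14, bypassing 10 and the Grignard step.
- LiSEt (EtSH, n-BuLi) in THF at 0 °C exchanges both auxiliaries to give the (2R,3R)-bis(S-ethyl thioester) F7.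
- Bromide 12 is converted with n-BuLi and B(Oi-Pr)3, then aqueous work-up, into [2,4-bis(methoxymethoxy)phenyl]boronic acid F8.
- A double Liebeskind–Srogl coupling joins them under neutral conditions to give 14, using Pd2(dba)3, tri(2-furyl)phosphine and Cu(O2CC4H3S) (copper thiophene-2-carboxylate) in THF at 50 °C.

Further compounds
F1 | step 3 | methyl (E)-4-hydroxycinnamate | COC(=O)/C=C/c1ccc(O)cc1
F2 | step 3 | racemic trans-dihydrobenzofuran diester, methyl 2-(4-hydroxyphenyl)-5-[(E)-3-methoxy-3-oxoprop-1-enyl]-2,3-dihydrobenzofuran-3-carboxylate (one enantiomer drawn) | COC(=O)/C=C/c1ccc2c(c1)[C@@H](C(=O)OC)[C@H](c1ccc(O)cc1)O2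
F3 | step 3 | racemic MOM-protected diester (one enantiomer drawn) | COC(=O)/C=C/c1ccc2c(c1)[C@@H](C(=O)OC)[C@H](c1ccc(OCOC)cc1)O2
F4 | step 3 | (2S,3S)-bis(Weinreb amide), enantiomer of 10 | O=C(/C=C/c1ccc2c(c1)[C@H](C(=O)N(C)OC)[C@@H](c1ccc(OCOC)cc1)O2)N(C)OC
F5 | step 7 | (2R,3R)-dialdehyde: 3-formyl-2-(4-methoxymethoxyphenyl)-5-[(E)-3-oxoprop-1-enyl]-2,3-dihydrobenzofuran | O=C/C=C/c1ccc2c(c1)[C@@H](C=O)[C@H](c1ccc(OCOC)cc1)O2
F6 | step 7 | bis(carbinol), ring stereocentres unchanged, mixture of epimers at both carbinol carbons | OC(/C=C/c1ccc2c(c1)[C@@H](C(O)c1ccc(OCOC)cc1OCOC)[C@H](c1ccc(OCOC)cc1)O2)c1ccc(OCOC)cc1OCOC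
F7 | step 5 | (2R,3R)-bis(S-ethyl thioester) | CCSC(=O)/C=C/c1ccc2c(c1)[C@@H](C(=O)SCC)[C@H](c1ccc(OCOC)cc1)O2
F8 | step 5 | [2,4-bis(methoxymethoxy)phenyl]boronic acid | COCOc1ccc(B(O)O)c(OCOC)c1
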